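**Plan**

- Cuts: the C15=C17 methylene is removed (Mannich/elimination) and C11–Cl is traced back to an 11,12-diol (chloride on a cyclic sulfate). The C11–C12 bond of the 14-membered ring is then cut: C11 (CHCl) and C12 (C(OH)CH3) are adjacent heteroatom-bearing ring carbons, the pattern left when a C11 aldehyde and a C12 methyl ketone are joined reductively. The seco keto aldehyde is cut further at the C12 ketone (Wacker), C13–C14 (allylation), the lactone C–O and C1–C2 (enolate alkylation).
- Forward: farnesol is trimmed to the C2–C11 bromo acetal and joined at C1 to a succinate imide. Allylation at C14 and lactonisation close the γ-lactone first. Wacker oxidation and acetal hydrolysis give the keto aldehyde, SmI2 then closes the 14-membered carbocycle, and chloride and the methylene come last.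
- Stereochemistry: both E alkenes are those of farnesol; C1 comes from the (R)-benzyl oxazolidinone and C14 from the isopinocampheyl allylborane. C12 and C11 arise in the ring closure (C12 relayed from C14 through the lactone, C11 as the threo partner), and C11 is then inverted by chloride.

Key step: step 15

Remark: atoms are numbered as in cembrane (ring C1–C14, C1 carrying C15 and C14 the lactone oxygen; C15 lactone α-carbon, C16 carbonyl, C17 methylene; "17-nor" names lack C17), and the (+)-α-pinene-derived allylborane is assumed to be used as a magnesium-salt-free solution.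

**Route**

Step 1
Reactants: 1 (2E,6E)-farnesol
Product: 2 (2E,6E)-farnesyl acetate
Conditions: Ac2O, pyridine, DMAP (cat.), CH2Cl2, 0 °C → rt
Reagents that add atoms: acetic anhydride, CC(=O)OC(C)=O
Why: DMAP-catalysed O-acylation of the primary allylic alcohol, which also lowers the electron density of the neighbouring alkene before the bromohydrin step.

Step 2
Reactants: 2 (2E,6E)-farnesyl acetate
Product: 3 (2E,6E)-10-bromo-11-hydroxy-10,11-dihydrofarnesyl acetate (racemic at C10)
Conditions: NBS, THF/H2O (3:1), 0 °C
Reagents that add atoms: N-bromosuccinimide, O=C1CCC(=O)N1Br; water, O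
Why: Electrophilic bromohydrin formation, in which the terminal isopropylidene alkene of the coiled triene is the most exposed in aqueous THF and water opens the bromonium ion at the tertiary carbon, the new racemic centre being removed in step 4.

Step 3
Reactants: 3 bromohydrin acetate
Product: 5 (2E,6E)-10,11-epoxy-10,11-dihydrofarnesol (racemic), via epoxy acetate 4 (not isolated)
Conditions: K2CO3, MeOH, rt
Reagents that add atoms: none
Why: Intramolecular Williamson-type displacement of bromide by the neighbouring alkoxide closes the epoxide, and carbonate-catalysed methanolysis (transesterification) removes the acetate in the same pot.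

Step 4
Reactants: 5 epoxy alcohol
Product: 7 (4E,8E)-10-hydroxy-4,8-dimethyldeca-4,8-dienal, via triol 6 (not isolated)
Conditions: H5IO6, THF/H2O, 0 °C
Reagents that add atoms: none
Why: Periodic acid hydrolyses the epoxide to the glycol and cleaves it (Malaprade glycol cleavage) to acetone and the aldehyde that becomes C11, without touching the trisubstituted alkenes or the allylic alcohol.

Step 5
Reactants: 7 hydroxy aldehyde
Product: 8 (2E,6E)-9-(1,3-dioxolan-2-yl)-3,7-dimethylnona-2,6-dien-1-ol
Conditions: HOCH2CH2OH, PPTS (cat.), benzene, reflux (Dean–Stark)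
Reagents that add atoms: ethylene glycol, OCCO
Why: Acid-catalysed acetalisation driven by azeotropic removal of water, the cyclic acetal masking the future C11 aldehyde against the enolate, hydride, borane and oxidation steps that follow.

Step 6
Reactants: 8 hydroxy acetal
Product: 9 2-[(3E,7E)-9-bromo-3,7-dimethylnona-3,7-dienyl]-1,3-dioxolane
Conditions: CBr4, PPh3, CH2Cl2, 0 °C
Reagents that add atoms: carbon tetrabromide, BrC(Br)(Br)Br
Why: Appel reaction, an SN2 displacement of the alkoxyphosphonium group by bromide at the primary allylic carbon under neutral conditions, which keeps the E geometry and the acetal.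

Step 7
Reactants: 10 4-tert-butoxy-4-oxobutanoic acid; 11 (R)-4-benzyl-1,3-oxazolidin-2-one
Product: 13 tert-butyl 4-[(4R)-4-benzyl-2-oxo-1,3-oxazolidin-3-yl]-4-oxobutanoate, via mixed pivalic anhydride 12 (not isolated)
Conditions: PivCl, Et3N, THF, −20 °C; then LiCl, 11, −20 °C → rt
Reagents that add atoms: none
Why: N-Acylation of the oxazolidinone through a mixed anhydride, the nitrogen attacking the unhindered succinyl carbonyl in preference to the pivaloyl carbonyl.

Step 8
Reactants: 13 succinate imide; 9 allylic bromide
Product: 15 tert-butyl (3R,5E,9E)-3-[(4R)-4-benzyl-2-oxo-1,3-oxazolidine-3-carbonyl]-12-(1,3-dioxolan-2-yl)-6,10-dimethyldodeca-5,9-dienoate, via sodium enolate 14 (not isolated)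
Conditions: NaHMDS, THF, −78 °C; then 9, −78 → −20 °C
Reagents that add atoms: none
Why: Evans asymmetric alkylation, in which the chelated Z sodium enolate of the imide (its α-protons being more acidic than those of the ester) is alkylated by the allylic bromide in SN2 fashion on the face opposite the benzyl group, setting the future C1 as 3R.

Step 9
Reactants: 15 alkylated imide
Product: 16 tert-butyl (3R,5E,9E)-12-(1,3-dioxolan-2-yl)-3-(hydroxymethyl)-6,10-dimethyldodeca-5,9-dienoate
Conditions: LiBH4, H2O (1 equiv), Et2O, 0 °C
Reagents that add atoms: none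
Why: Reductive cleavage of the N-acyl oxazolidinone by LiBH4, which reduces the activated exocyclic imide carbonyl much faster than the tert-butyl ester, releases the auxiliary and leaves the C1 centre untouched.

Step 10
Reactants: 16 hydroxy ester
Product: 17 tert-butyl (3R,5E,9E)-12-(1,3-dioxolan-2-yl)-3-formyl-6,10-dimethyldodeca-5,9-dienoate
Conditions: Dess–Martin periodinane, CH2Cl2, 0 °C → rt
Reagents that add atoms: none
Why: Dess–Martin oxidation of the primary alcohol under base-free conditions, chosen so that the α-branched aldehyde does not epimerise at C1 before it is used at once in step 11.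

Step 11
Reactants: 17 aldehyde
Product: 19 tert-butyl (3R,5E,9E)-12-(1,3-dioxolan-2-yl)-3-[(1S)-1-hydroxybut-3-enyl]-6,10-dimethyldodeca-5,9-dienoate, via dialkylborinate 18 (not isolated)
Conditions: (−)-Ipc2B(allyl), Et2O, −78 °C; then NaOH, H2O2, 0 °C → rt
Reagents that add atoms: (−)-B-allyldiisopinocampheylborane of the (+)-α-pinene series, C=CCB([C@@H]1C[C@@H]2C[C@H]([C@H]1C)C2(C)C)[C@@H]1C[C@@H]2C[C@H]([C@H]1C)C2(C)C
Why: Brown allylation, in which allyl transfer through a closed chair-like six-membered transition state under reagent control by the isopinocampheyl groups sets C14 as S, overriding the weak bias of the neighbouring C1 centre, before oxidative work-up cleaves the borinate.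

Step 12
Reactants: 19 homoallylic alcohol
Product: 20 (4R,5S)-4-[(2E,6E)-9-(1,3-dioxolan-2-yl)-3,7-dimethylnona-2,6-dienyl]-5-(prop-2-enyl)oxolan-2-one
Conditions: CSA (cat.), CH2Cl2, rt → 40 °C
Reagents that add atoms: none
Why: Acid-catalysed lactonisation (intramolecular transesterification) of the γ-hydroxy tert-butyl ester closes the five-membered lactone with both centres as spectators, so the C1 and C14 substituents end up trans, and the dioxolane should survive because the medium is anhydrous.

Step 13
Reactants: 20 allyl lactone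
Product: 21 (4R,5S)-4-[(2E,6E)-9-(1,3-dioxolan-2-yl)-3,7-dimethylnona-2,6-dienyl]-5-(2-oxopropyl)oxolan-2-one
Conditions: PdCl2 (10 mol %), Cu(OAc)2 (20 mol %), O2 (1 atm), DMA/H2O (7:1), rt
Reagents that add atoms: water, O
Why: Tsuji–Wacker oxidation, in which Markovnikov hydroxypalladation of the only monosubstituted alkene gives the C12 methyl ketone while the trisubstituted alkenes do not react, the Cu(OAc)2 variant keeping the medium mild enough for the acetal.

Step 14
Reactants: 21 keto acetal
Product: 22 (4E,8E)-4,8-dimethyl-10-[(2S,3R)-5-oxo-2-(2-oxopropyl)oxolan-3-yl]deca-4,8-dienal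
Conditions: 1 M HCl, THF, rt
Reagents that add atoms: water, O
Why: Acid-catalysed acetal hydrolysis frees the C11 aldehyde, dilute acid being tolerated by the lactone, the alkenes and the β-acyloxy ketone, which under base would lose the carboxylate by β-elimination.

Step 15
Reactants: 22 seco keto aldehyde
Product: 23 (1R,3E,7E,11R,12R,14S)-11,12-dihydroxy-17-norcembra-3,7-dien-16,14-olide
Conditions: SmI2 (0.1 M in THF, 3 equiv), THF, rt, 22 added over 10 h (final 0.002 M); then H2O
Reagents that add atoms: none
Why: SmI2 (divalent samarium) transfers one electron to the aldehyde, the more easily reduced carbonyl, and the C11 ketyl bound to trivalent samarium attacks the samarium-coordinated C12 methyl ketone while a second equivalent supplies the second electron, so that a samarium diolate forms and water releases the diol. The closest known reaction type is the intramolecular pinacol (reductive carbonyl–carbonyl) coupling of keto aldehydes with SmI2 or low-valent titanium, which has been applied to 14-membered cembranoid diols. The 14-membered carbocycle closes by C11–C12 bond formation between the two chain ends, the trans-lactone serving as a rigid turn that holds C13 and C2 on opposite faces, and slow addition to a final 0.002 M should favour ring closure over intermolecular coupling. C12 is expected to be controlled by the C14 stereocentre, whose acetonyl arm is fixed by the lactone so that samarium held between the ketone oxygen and the lactone oxygen should expose the ketone face leading to 12R; this relay is the least certain element of the route, since open-chain chelate models would favour the other face. C11 is controlled by the five-membered samarium diolate of the transition state, in which the two oxygens are gauche while C10 and C13 stay anti, which corresponds to the threo (11R,12R) diol. The step needs chemoselectivity for the two carbonyls over the lactone and the alkenes, secured because a saturated ester and isolated trisubstituted alkenes are not reduced by SmI2 in THF without HMPA or a proton source.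

Step 16
Reactants: 23 threo diol
Product: 25 11,12-cyclic sulfate of 23, via cyclic sulfite 24 (not isolated)
Conditions: SOCl2, Et3N, CH2Cl2, 0 °C; then RuCl3·3H2O (1 mol %), NaIO4, MeCN/H2O, 0 °C, 10 min
Reagents that add atoms: thionyl chloride, O=S(Cl)Cl; sodium periodate, [Na+].[O-]I(=O)(=O)=O
Why: Two-stage cyclic sulfate formation (cyclic sulfite, then RuO4-catalysed oxidation at sulfur) makes only O–S bonds, so C11 and C12 keep their configuration, and the fast sulfur oxidation is stopped after minutes so that the trisubstituted alkenes should be spared.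

Step 17
Reactants: 25 cyclic sulfate
Product: 27 (1R,3E,7E,11S,12R,14S)-11-chloro-12-hydroxy-17-norcembra-3,7-dien-16,14-olide, via lithium chloroalkyl sulfate 26 (not isolated)
Conditions: LiCl, DMF, 40 °C; then H2SO4 (cat.), H2O, THF, rt
Reagents that add atoms: lithium chloride, [Li+].[Cl-]
Why: SN2 ring opening of the cyclic sulfate by chloride at the secondary C11, the tertiary C12 being closed to backside attack, inverts C11 from R to S, and acid hydrolysis of the tertiary sulfate monoester by S–O cleavage returns the C12 alcohol with retention.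

Step 18
Reactants: 27 chlorohydrin lactone
Product: 28 12-O-trimethylsilyl ether of 27
Conditions: TMSOTf, 2,6-lutidine, CH2Cl2, −78 °C
Reagents that add atoms: trimethylsilyl trifluoromethanesulfonate, C[Si](C)(C)OS(=O)(=O)C(F)(F)F
Why: Silylation of the hindered tertiary alcohol with the silyl triflate, so that no alkoxide can form beside the C11 chloride and close the epoxide when the lactone is enolised in step 19.

Step 19
Reactants: 28 silyl-protected chlorohydrin lactone
Product: 33 (1R,3E,7E,11S,12R,14S)-11-chloro-12-hydroxycembra-3,7,15(17)-trien-16,14-olide (target), via lithium enolate 29 (not isolated), via Mannich base 30 (not isolated), via methiodide 31 (not isolated), via silyl ether 32 (not isolated)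
Conditions: LDA, THF, −78 °C; CH2=NMe2+ I−, −78 °C → rt; MeI, CH2Cl2, rt; aq. NaHCO3; then AcOH/THF/H2O (3:1:1), rt
Reagents that add atoms: Eschenmoser's salt (N,N-dimethylmethyleneiminium iodide), C=[N+](C)C.[I-]
Why: α-Methylenation of the lactone by the Mannich route (aminomethylation of the lithium enolate, N-methylation, Hofmann-type β-elimination of trimethylamine), the transient C15 centre vanishing in the C15=C17 alkene, followed by mild acid cleavage of the silyl ether, which the chlorohydrin tolerates whereas base would close the epoxide.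

**Compound list**

1 | (2E,6E)-farnesol | CC(C)=CCC/C(C)=C/CC/C(C)=C/CO | starting material
2 | (2E,6E)-farnesyl acetate | CC(C)=CCC/C(C)=C/CC/C(C)=C/COC(C)=O | intermediate
3 | (2E,6E)-10-bromo-11-hydroxy-10,11-dihydrofarnesyl acetate (racemic at C10) | CC(C)(O)C(Br)CC/C(C)=C/CC/C(C)=C/COC(C)=O | intermediate
4 | (2E,6E)-10,11-epoxy-10,11-dihydrofarnesyl acetate (racemic) | CC1(C)OC1CC/C(C)=C/CC/C(C)=C/COC(C)=O | intermediate
5 | (2E,6E)-10,11-epoxy-10,11-dihydrofarnesol (racemic) | CC1(C)OC1CC/C(C)=C/CC/C(C)=C/CO | intermediate
6 | (2E,6E)-3,7,11-trimethyldodeca-2,6-diene-1,10,11-triol (racemic) | CC(C)(O)C(O)CC/C(C)=C/CC/C(C)=C/CO | intermediate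
7 | (4E,8E)-10-hydroxy-4,8-dimethyldeca-4,8-dienal | O=CCC/C(C)=C/CC/C(C)=C/CO | intermediate
8 | (2E,6E)-9-(1,3-dioxolan-2-yl)-3,7-dimethylnona-2,6-dien-1-ol | OC/C=C(C)/CC/C=C(C)/CCC1OCCO1 | intermediate
9 | 2-[(3E,7E)-9-bromo-3,7-dimethylnona-3,7-dienyl]-1,3-dioxolane | BrC/C=C(C)/CC/C=C(C)/CCC1OCCO1 | intermediate
10 | 4-tert-butoxy-4-oxobutanoic acid (mono-tert-butyl succinate) | CC(C)(C)OC(=O)CCC(=O)O | starting material
11 | (R)-4-benzyl-1,3-oxazolidin-2-one | O=C1N[C@H](Cc2ccccc2)CO1 | starting material
12 | mixed anhydride of 10 with pivalic acid | CC(C)(C)OC(=O)CCC(=O)OC(=O)C(C)(C)C | intermediate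
13 | tert-butyl 4-[(4R)-4-benzyl-2-oxo-1,3-oxazolidin-3-yl]-4-oxobutanoate | CC(C)(C)OC(=O)CCC(=O)N1[C@H](Cc2ccccc2)COC1=O | intermediate
14 | sodium Z-enolate of 13 | [Na+].[O-]/C(=C\CC(=O)OC(C)(C)C)N1[C@H](Cc2ccccc2)COC1=O | intermediate
15 | tert-butyl (3R,5E,9E)-3-[(4R)-4-benzyl-2-oxo-1,3-oxazolidine-3-carbonyl]-12-(1,3-dioxolan-2-yl)-6,10-dimethyldodeca-5,9-dienoate | CC(C)(C)OC(=O)C[C@H](C(=O)N1[C@H](Cc2ccccc2)COC1=O)C/C=C(C)/CC/C=C(C)/CCC1OCCO1 | intermediate
16 | tert-butyl (3R,5E,9E)-12-(1,3-dioxolan-2-yl)-3-(hydroxymethyl)-6,10-dimethyldodeca-5,9-dienoate | CC(C)(C)OC(=O)C[C@H](CO)C/C=C(C)/CC/C=C(C)/CCC1OCCO1 | intermediate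
17 | tert-butyl (3R,5E,9E)-12-(1,3-dioxolan-2-yl)-3-formyl-6,10-dimethyldodeca-5,9-dienoate | CC(C)(C)OC(=O)C[C@H](C=O)C/C=C(C)/CC/C=C(C)/CCC1OCCO1 | intermediate
18 | O-bis(isopinocampheyl)borinate of 19 | CC(C)(C)OC(=O)C[C@H]([C@@H](OB([C@@H]1C[C@@H]2C[C@H]([C@H]1C)C2(C)C)[C@@H]1C[C@@H]2C[C@H]([C@H]1C)C2(C)C)CC=C)C/C=C(C)/CC/C=C(C)/CCC1OCCO1 | intermediate
19 | tert-butyl (3R,5E,9E)-12-(1,3-dioxolan-2-yl)-3-[(1S)-1-hydroxybut-3-enyl]-6,10-dimethyldodeca-5,9-dienoate | CC(C)(C)OC(=O)C[C@H]([C@@H](O)CC=C)C/C=C(C)/CC/C=C(C)/CCC1OCCO1 | intermediate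
20 | (4R,5S)-4-[(2E,6E)-9-(1,3-dioxolan-2-yl)-3,7-dimethylnona-2,6-dienyl]-5-(prop-2-enyl)oxolan-2-one | C=CC[C@@H]1OC(=O)C[C@H]1C/C=C(C)/CC/C=C(C)/CCC2OCCO2 | intermediate
21 | (4R,5S)-4-[(2E,6E)-9-(1,3-dioxolan-2-yl)-3,7-dimethylnona-2,6-dienyl]-5-(2-oxopropyl)oxolan-2-one | CC(=O)C[C@@H]1OC(=O)C[C@H]1C/C=C(C)/CC/C=C(C)/CCC2OCCO2 | intermediate
22 | (4E,8E)-4,8-dimethyl-10-[(2S,3R)-5-oxo-2-(2-oxopropyl)oxolan-3-yl]deca-4,8-dienal (seco keto aldehyde) | CC(=O)C[C@@H]1OC(=O)C[C@H]1C/C=C(C)/CC/C=C(C)/CCC=O | intermediate
23 | (1R,3E,7E,11R,12R,14S)-11,12-dihydroxy-17-norcembra-3,7-dien-16,14-olide | C1C(=O)O[C@H]2C[C@@](C)(O)[C@H](O)CC/C(C)=C/CC/C(C)=C/C[C@H]12 | intermediate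
24 | 11,12-cyclic sulfite of 23 (both configurations at sulfur) | C1C(=O)O[C@H]2C[C@@](C)(O3)[C@H](OS3=O)CC/C(C)=C/CC/C(C)=C/C[C@H]12 | intermediate
25 | 11,12-cyclic sulfate of 23 | C1C(=O)O[C@H]2C[C@@](C)(O3)[C@H](OS3(=O)=O)CC/C(C)=C/CC/C(C)=C/C[C@H]12 | intermediate
26 | lithium 12-O-sulfate of 27 | C1C(=O)O[C@H]2C[C@@](C)(OS(=O)(=O)[O-])[C@@H](Cl)CC/C(C)=C/CC/C(C)=C/C[C@H]12.[Li+] | intermediate
27 | (1R,3E,7E,11S,12R,14S)-11-chloro-12-hydroxy-17-norcembra-3,7-dien-16,14-olide | C1C(=O)O[C@H]2C[C@@](C)(O)[C@@H](Cl)CC/C(C)=C/CC/C(C)=C/C[C@H]12 | intermediate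
28 | 12-O-trimethylsilyl ether of 27 | C1C(=O)O[C@H]2C[C@@](C)(O[Si](C)(C)C)[C@@H](Cl)CC/C(C)=C/CC/C(C)=C/C[C@H]12 | intermediate
29 | lithium enolate of 28 | C1=C([O-])O[C@H]2C[C@@](C)(O[Si](C)(C)C)[C@@H](Cl)CC/C(C)=C/CC/C(C)=C/C[C@H]12.[Li+] | intermediate
30 | 15-[(dimethylamino)methyl] derivative of 28 (C15 epimers) | CN(C)CC1C(=O)O[C@H]2C[C@@](C)(O[Si](C)(C)C)[C@@H](Cl)CC/C(C)=C/CC/C(C)=C/C[C@H]12 | intermediate
31 | trimethylammonium iodide derived from 30 | C[N+](C)(C)CC1C(=O)O[C@H]2C[C@@](C)(O[Si](C)(C)C)[C@@H](Cl)CC/C(C)=C/CC/C(C)=C/C[C@H]12.[I-] | intermediate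
32 | 12-O-trimethylsilyl ether of 33 | C=C1C(=O)O[C@H]2C[C@@](C)(O[Si](C)(C)C)[C@@H](Cl)CC/C(C)=C/CC/C(C)=C/C[C@H]12 | intermediate
33 | (1R,3E,7E,11S,12R,14S)-11-chloro-12-hydroxycembra-3,7,15(17)-trien-16,14-olide (CNP0247658.1) | C=C1C(=O)O[C@H]2C[C@@](C)(O)[C@@H](Cl)CC/C(C)=C/CC/C(C)=C/C[C@H]12 | target

**Step count and risks**

Total step count: 19. Longest linear sequence: 18 steps (steps 1–6 and 8–19; step 7 makes the imide in one step from purchased materials).

The three steps most likely to fail:

1. Step 15. The process at risk is stereocontrol in the ring closure. The tethered ketyl may approach with C10 gauche to C13 (erythro diol) or reach the other face of the ketone, and intermolecular coupling competes if the addition is too fast. The fallback sets out from 22 and returns at 27. The erythro product, (1R,3E,7E,11S,12R,14S)-11,12-dihydroxy-17-norcembra-3,7-dien-16,14-olide F1, is carried on by a different C11 chemistry. MsCl/Et3N should sulfonylate only the secondary hydroxyl to give the 11-methanesulfonate F2. DBU then closes the trans-11,12-epoxide F3 with inversion at C11, and Li2CuCl4 in THF delivers chloride to the less substituted C11 with a second inversion, giving 27. Diols of the 12S series F4 cannot be corrected at the tertiary centre; NaIO4 glycol cleavage would turn them back into 22 for another pass.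

2. Step 16. The process at risk is over-oxidation: the RuO4 formed in the second stage may attack the two trisubstituted alkenes while the sulfite is being oxidised. The fallback sets out from 23 and returns at 27. The cyclic sulfite 24 is isolated and used itself as the electrophile. LiCl in DMF at 80–90 °C should open it at C11 with inversion to the lithium chloroalkyl sulfite F5, which loses SO2 on acidic work-up to give 27. No oxidant then meets the alkenes, and step 17 is bypassed.

3. Step 17. The process at risk is slow or misdirected substitution at C11, which is flanked by the fully substituted C12; elimination or ionisation of the tertiary sulfate during hydrolysis could result. The fallback sets out from 23 and returns at 27, inverting C11 at the diol stage instead. Parikh–Doering oxidation (SO3·pyridine, DMSO, iPr2NEt) of the secondary alcohol gives the 12-hydroxy-11-ketone F6. Chelation-controlled reduction with Zn(BH4)2 (Cram chelate, hydride from the methyl side) should give the erythro diol F1. The mesylate F2 and epoxide F3 sequence described for step 15 then places chloride by epoxide opening.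

**Further compounds**

F1 | step 15 | (1R,3E,7E,11S,12R,14S)-11,12-dihydroxy-17-norcembra-3,7-dien-16,14-olide | C1C(=O)O[C@H]2C[C@@](C)(O)[C@@H](O)CC/C(C)=C/CC/C(C)=C/C[C@H]12
F2 | step 15 | 11-O-methanesulfonate of F1 | C1C(=O)O[C@H]2C[C@@](C)(O)[C@@H](OS(C)(=O)=O)CC/C(C)=C/CC/C(C)=C/C[C@H]12
F3 | step 15 | (1R,3E,7E,11R,12R,14S)-11,12-epoxy-17-norcembra-3,7-dien-16,14-olide | C1C(=O)O[C@H]2C[C@@](C)(O3)[C@H]3CC/C(C)=C/CC/C(C)=C/C[C@H]12
F4 | step 15 | (1R,3E,7E,12S,14S)-11,12-dihydroxy-17-norcembra-3,7-dien-16,14-olide (either C11 epimer) | C1C(=O)O[C@H]2C[C@](C)(O)C(O)CC/C(C)=C/CC/C(C)=C/C[C@H]12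
F5 | step 16 | lithium 12-O-sulfite of 27 | C1C(=O)O[C@H]2C[C@@](C)(OS(=O)[O-])[C@@H](Cl)CC/C(C)=C/CC/C(C)=C/C[C@H]12.[Li+]
F6 | step 17 | (1R,3E,7E,12R,14S)-12-hydroxy-11-oxo-17-norcembra-3,7-dien-16,14-olide | C1C(=O)O[C@H]2C[C@@](C)(O)C(=O)CC/C(C)=C/CC/C(C)=C/C[C@H]12
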